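## Retrosynthetic overview

1. The target is disconnected last by a ring contraction: a Meinwald (semipinacol-type) 1,2-alkyl shift of a 2-(acetoxymethyl)-3,4-epoxycyclohexene carrying the side chain on C5 gives the formylcyclopentene, and the double bond is then moved into conjugation.
2. That vinyl epoxide comes from syn-dehydration of an epoxy tertiary alcohol, which comes from OH-directed epoxidation of a 4-substituted 1-(acetoxymethyl)cyclohex-2-en-1-ol.
3. The cyclohexenol is cut between the ring carbon and the side-chain α-carbon: an aldehyde enamine adds to the π-allyl complex of an enantiopure cyclohexadiene monoepoxide, which sets both stereocentres.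
4. The epoxide comes from cyclohex-2-enone (dienyl triflate, hydroxymethylation, Sharpless epoxidation, acetylation); the aldehyde comes from 5-bromo-2-methylpent-2-ene, acetylide, Me3Al and but-3-enenitrile (carboalumination, B-alkyl Suzuki coupling).
5. Ring order: the six-membered carbocycle is bought; first oxirane (step 7), second oxirane (step 10), cyclopentene by contraction of the cyclohexene (step 12).

Assumption: the SMILES encodes the (3S) ring centre and the (2R,5E) side chain, and compounds 1, 2, 6 and 10 are bought.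

## Route

Step 1
Reactants: 1 5-bromo-2-methylpent-2-ene; 2 lithium acetylide–ethylenediamine complex
Product: 3 6-methylhept-5-en-1-yne
Conditions: DMSO, 10 → 23 °C
Reagents that add atoms: none
Why: SN2 alkylation of an acetylide by a primary homoallylic bromide in a dipolar aprotic solvent is a standard terminal-alkyne synthesis and creates no stereo element.

Step 2
Reactants: 3 6-methylhept-5-en-1-yne
Product: 5 (1E)-1-iodo-2,6-dimethylhepta-1,5-diene, via alkenylalane 4 (not isolated)
Conditions: Me3Al (2 equiv), Cp2ZrCl2 (0.2 equiv), CH2Cl2, 23 °C; then iodine, THF, −30 → 0 °C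
Reagents that add atoms: trimethylaluminium C[Al](C)C; iodine [I][I]
Why: Negishi zirconium-catalysed carboalumination adds Me and Al syn with Me on the internal carbon, and iodinolysis of the C–Al bond goes with retention, so the trisubstituted alkene is fixed as E.

Step 3
Reactants: 5 (1E)-1-iodo-2,6-dimethylhepta-1,5-diene; 6 but-3-enenitrile
Product: 8 (5E)-6,10-dimethylundeca-5,9-dienenitrile, via cyanopropylborane 7 (not isolated)
Conditions: 6, 9-BBN-H, THF, 0 → 23 °C; then 5, PdCl2(dppf) (5 mol %), aq. K3PO4, DMF, 23 → 50 °C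
Reagents that add atoms: none
Why: anti-Markovnikov hydroboration followed by B-alkyl Suzuki–Miyaura coupling joins the sp3 and sp2 carbons with retention of alkene geometry and tolerates the nitrile.

Step 4
Reactants: 8 (5E)-6,10-dimethylundeca-5,9-dienenitrile
Product: 9 (5E)-6,10-dimethylundeca-5,9-dienal
Conditions: i-Bu2AlH (1.2 equiv), CH2Cl2, −78 °C; then aq. tartaric acid, 0 °C
Reagents that add atoms: water O
Why: partial hydride reduction of the nitrile stops at the N-aluminoimine, which hydrolyses to the aldehyde without touching the alkenes.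

Step 5
Reactants: 10 cyclohex-2-en-1-one
Product: 11 cyclohexa-1,3-dien-1-yl trifluoromethanesulfonate
Conditions: Tf2O (1.1 equiv), 2,6-di-tert-butyl-4-methylpyridine (1.2 equiv), CH2Cl2, 0 → 23 °C
Reagents that add atoms: trifluoromethanesulfonic anhydride O=S(=O)(OS(=O)(=O)C(F)(F)F)C(F)(F)F
Why: Stang-type O-triflation of an enone with a hindered base removes the γ-proton and gives the through-conjugated 1-triflyloxy-1,3-diene, as with steroidal enones.

Step 6
Reactants: 11 cyclohexa-1,3-dien-1-yl trifluoromethanesulfonate
Product: 12 (cyclohexa-1,3-dien-1-yl)methanol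
Conditions: Bu3SnCH2OH (1.2 equiv), Pd(PPh3)4 (5 mol %), LiCl (3 equiv), THF, 60 °C
Reagents that add atoms: (tributylstannyl)methanol OC[Sn](CCCC)(CCCC)CCCC
Why: Stille (Kosugi–Migita) hydroxymethylation of an alkenyl triflate transfers the CH2OH group in preference to butyl and leaves the diene in place.

Step 7
Reactants: 12 (cyclohexa-1,3-dien-1-yl)methanol
Product: 13 [(1R,6R)-7-oxabicyclo[4.1.0]hept-4-en-1-yl]methanol
Conditions: Ti(OiPr)4 (10 mol %), D-(−)-diethyl tartrate (12 mol %), t-BuOOH (1.5 equiv), 4 Å MS, CH2Cl2, −25 °C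
Reagents that add atoms: tert-butyl hydroperoxide CC(C)(C)OO
Why: Katsuki–Sharpless asymmetric epoxidation oxidises only the allylic-alcohol double bond of the dienol, and the D-tartrate ligand delivers oxygen to the face that gives the (1R,6R) epoxide (the L-tartrate gives the 2S,3S series with E-allylic alcohols).

Step 8
Reactants: 13 [(1R,6R)-7-oxabicyclo[4.1.0]hept-4-en-1-yl]methanol
Product: 14 [(1R,6R)-7-oxabicyclo[4.1.0]hept-4-en-1-yl]methyl acetate
Conditions: Ac2O, Et3N, DMAP (cat.), CH2Cl2, 0 °C
Reagents that add atoms: acetic anhydride CC(=O)OC(C)=O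
Why: DMAP-catalysed acetylation of the primary alcohol is fast under basic conditions that leave the acid-sensitive vinyl epoxide and both stereocentres untouched.

Step 9
Reactants: 9 (5E)-6,10-dimethylundeca-5,9-dienal; 14 [(1R,6R)-7-oxabicyclo[4.1.0]hept-4-en-1-yl]methyl acetate
Product: 15 [(1S,4R)-4-[(2R,5E)-6,10-dimethyl-1-oxoundeca-5,9-dien-2-yl]-1-hydroxycyclohex-2-en-1-yl]methyl acetate
Conditions: Pd(PPh3)4 (5 mol %), (S)-2-[diphenyl(trimethylsilyloxy)methyl]pyrrolidine (20 mol %), THF, 0 → 23 °C
Reagents that add atoms: none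
Why: Proposed new method: zerovalent palladium opens the vinyl epoxide with inversion to a π-allyl/alkoxide zwitterion, and the (E)-enamine formed from 9 and the amine attacks the unhindered distal allyl terminus anti to palladium through its Si face, so the ring centre C4 (R) is fixed 1,4-cis to the oxygen by the epoxide (net retention) and the side-chain centre C2′ (R) by the amine; the closest known reactions are the dual palladium/secondary-amine α-allylation of aldehydes with allylic acetates and the Tsuji–Trost 1,4-cis alkylation of cyclic vinyl epoxides by soft carbon acids.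

Step 10
Reactants: 15 [(1S,4R)-4-[(2R,5E)-6,10-dimethyl-1-oxoundeca-5,9-dien-2-yl]-1-hydroxycyclohex-2-en-1-yl]methyl acetate
Product: 16 [(1R,2R,5S,6R)-5-[(2R,5E)-6,10-dimethyl-1-oxoundeca-5,9-dien-2-yl]-2-hydroxy-7-oxabicyclo[4.1.0]heptan-2-yl]methyl acetate
Conditions: VO(acac)2 (5 mol %), t-BuOOH (1.3 equiv), CH2Cl2, 0 °C
Reagents that add atoms: tert-butyl hydroperoxide CC(C)(C)OO
Why: hydroxyl-directed vanadium-catalysed epoxidation oxidises the allylic-alcohol double bond far faster than the isolated trisubstituted alkenes and delivers oxygen syn to the tertiary OH (the epoxide configuration is erased in step 12).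

Step 11
Reactants: 16 [(1R,2R,5S,6R)-5-[(2R,5E)-6,10-dimethyl-1-oxoundeca-5,9-dien-2-yl]-2-hydroxy-7-oxabicyclo[4.1.0]heptan-2-yl]methyl acetate
Product: 17 [(1S,5S,6R)-5-[(2R,5E)-6,10-dimethyl-1-oxoundeca-5,9-dien-2-yl]-7-oxabicyclo[4.1.0]hept-2-en-2-yl]methyl acetate
Conditions: Burgess reagent (2 equiv), PhMe, 60 °C
Reagents that add atoms: none
Why: Burgess dehydration is a syn (Ei) elimination through the sulfamate ester; a ring C3–H is syn to the tertiary OH whereas the epoxide C–H is anti, so the endocyclic trisubstituted alkene forms and turns the epoxide into an allylic one.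

Step 12
Reactants: 17 [(1S,5S,6R)-5-[(2R,5E)-6,10-dimethyl-1-oxoundeca-5,9-dien-2-yl]-7-oxabicyclo[4.1.0]hept-2-en-2-yl]methyl acetate
Product: 19 [(3S)-2-formyl-3-[(2R,5E)-6,10-dimethyl-1-oxoundeca-5,9-dien-2-yl]cyclopent-1-en-1-yl]methyl acetate, via cyclopent-2-ene carbaldehyde 18 (not isolated)
Conditions: BF3·OEt2 (0.2 equiv), CH2Cl2, −78 °C; then Et3N (0.5 equiv), −78 → 23 °C
Reagents that add atoms: none
Why: Meinwald rearrangement: BF3 ionises the allylic C1–O bond to an allyl cation and the ring bond C6–C5 shifts to C1 (semipinacol-type 1,2-alkyl shift with retention at the migrating C5), which expels C6 as the formyl group and contracts the cyclohexene to a cyclopentene; opening at the other epoxide carbon would give the same skeleton, and Et3N then moves the double bond into conjugation, leaving the (3S) and (2′R) centres untouched.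

## Compound list

1 | 5-bromo-2-methylpent-2-ene | CC(C)=CCCBr | starting material
2 | lithium acetylide–ethylenediamine complex | [Li+].[C-]#C.NCCN | starting material
3 | 6-methylhept-5-en-1-yne | C#CCCC=C(C)C | intermediate
4 | [(1E)-2,6-dimethylhepta-1,5-dien-1-yl]dimethylalumane | C[Al](C)/C=C(\C)CCC=C(C)C | intermediate (not isolated)
5 | (1E)-1-iodo-2,6-dimethylhepta-1,5-diene | I/C=C(\C)CCC=C(C)C | intermediate
6 | but-3-enenitrile | C=CCC#N | starting material
7 | 4-(9-borabicyclo[3.3.1]nonan-9-yl)butanenitrile | N#CCCCB1C2CCCC1CCC2 | intermediate (not isolated)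
8 | (5E)-6,10-dimethylundeca-5,9-dienenitrile | N#CCCC/C=C(\C)CCC=C(C)C | intermediate
9 | (5E)-6,10-dimethylundeca-5,9-dienal | O=CCCC/C=C(\C)CCC=C(C)C | intermediate
10 | cyclohex-2-en-1-one | O=C1C=CCCC1 | starting material
11 | cyclohexa-1,3-dien-1-yl trifluoromethanesulfonate | O=S(=O)(OC1=CC=CCC1)C(F)(F)F | intermediate
12 | (cyclohexa-1,3-dien-1-yl)methanol | OCC1=CC=CCC1 | intermediate
13 | [(1R,6R)-7-oxabicyclo[4.1.0]hept-4-en-1-yl]methanol (epoxide on the former C1=C2 bond of the dienol) | OC[C@@]12O[C@@H]1C=CCC2 | intermediate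
14 | [(1R,6R)-7-oxabicyclo[4.1.0]hept-4-en-1-yl]methyl acetate | CC(=O)OC[C@@]12O[C@@H]1C=CCC2 | intermediate
15 | [(1S,4R)-4-[(2R,5E)-6,10-dimethyl-1-oxoundeca-5,9-dien-2-yl]-1-hydroxycyclohex-2-en-1-yl]methyl acetate (OH and side chain cis) | CC(=O)OC[C@@]1(O)C=C[C@H]([C@H](C=O)CC/C=C(\C)CCC=C(C)C)CC1 | intermediate
16 | [(1R,2R,5S,6R)-5-[(2R,5E)-6,10-dimethyl-1-oxoundeca-5,9-dien-2-yl]-2-hydroxy-7-oxabicyclo[4.1.0]heptan-2-yl]methyl acetate (epoxide syn to OH) | CC(=O)OC[C@@]1(O)[C@@H]2O[C@@H]2[C@H]([C@H](C=O)CC/C=C(\C)CCC=C(C)C)CC1 | intermediate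
17 | [(1S,5S,6R)-5-[(2R,5E)-6,10-dimethyl-1-oxoundeca-5,9-dien-2-yl]-7-oxabicyclo[4.1.0]hept-2-en-2-yl]methyl acetate | CC(=O)OCC1=CC[C@@H]([C@H](C=O)CC/C=C(\C)CCC=C(C)C)[C@H]2O[C@@H]12 | intermediate
18 | [(4S)-5-formyl-4-[(2R,5E)-6,10-dimethyl-1-oxoundeca-5,9-dien-2-yl]cyclopent-1-en-1-yl]methyl acetate (C5 configuration not defined; it is lost on conjugation) | CC(=O)OCC1=CC[C@@H]([C@H](C=O)CC/C=C(\C)CCC=C(C)C)C1C=O | intermediate (not isolated)
19 | [(3S)-2-formyl-3-[(2R,5E)-6,10-dimethyl-1-oxoundeca-5,9-dien-2-yl]cyclopent-1-en-1-yl]methyl acetate | CC(=O)OCC1=C(C=O)[C@H]([C@H](C=O)CC/C=C(\C)CCC=C(C)C)CC1 | target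

## Step count and risks

Total steps: 12. Longest linear sequence: 8 steps (1–4, then 9–12; the branch 5–8, then 9–12 is equally long).

Steps most likely to fail:

Step 9 (the new dual-catalytic union). Risks are N-allylation of the amine catalyst, β-hydride loss from the π-allyl complex (dienol, then arene), slow attack at a secondary ring terminus, a mismatched catalyst/substrate pair, and acetyl migration in the tertiary alkoxide. The fallback uses known chemistry, sets out from 9 and 14 and comes back at 15; it replaces catalytic enamine formation by a stoichiometric chiral auxiliary. Aldehyde 9 is condensed (4 Å MS, benzene) with (S)-2-(methoxymethyl)pyrrolidine to the isolated enamine (2S)-1-[(1E,5E)-6,10-dimethylundeca-1,5,9-trien-1-yl]-2-(methoxymethyl)pyrrolidine F1. F1 is then alkylated by 14 under plain Tsuji–Trost conditions (Pd(PPh3)4, THF, 23 °C). Pre-formed enamines are established neutral nucleophiles for π-allylpalladium, and cyclic vinyl epoxides are established 1,4-cis electrophiles. Buffered hydrolysis (aq. AcOH/NaOAc) releases 15; the antipodal amine is used if the sense of induction at C2′ demands it.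

Step 11 (dehydration of a tertiary alcohol next to an epoxide). Risks are ionisation of the sulfamate with participation of the epoxide or the acetate, and poor regiocontrol of the elimination. The fallback sets out from 15 and comes back at 17; it reverses the order of the two operations. The more labile tertiary allylic alcohol of 15 is dehydrated first (Burgess reagent, THF, 23 °C) to the conjugated diene [(4R)-4-[(2R,5E)-6,10-dimethyl-1-oxoundeca-5,9-dien-2-yl]cyclohexa-1,5-dien-1-yl]methyl acetate F2. Only the cis-disubstituted diene double bond of F2 is then epoxidised with (S,S)-(salen)MnCl, that is [N,N′-bis(3,5-di-tert-butylsalicylidene)-1,2-cyclohexanediaminato]manganese chloride, with NaOCl and 4-phenylpyridine N-oxide in CH2Cl2 at 0 °C. This catalyst prefers conjugated cis-alkenes over the isolated trisubstituted alkenes of the chain, and the salen enantiomer is chosen to give 17; face selectivity is not critical because the epoxide carbons lose their configuration in step 12.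

Step 12 (the ring contraction). Risks are a competing 1,2-hydride shift to the cyclohexenone, proton loss from the allyl cation to a dienol and then an arene, and capture of the cation by a chain alkene. The fallback sets out from 17 and comes back at 19; it splits the rearrangement into two discrete events (halohydrin semipinacol). MgBr2·OEt2 (Et2O, −20 °C) opens the allylic C–O bond by SN2 to the trans-bromohydrin [(4S,5R,6R)-6-bromo-5-hydroxy-4-[(2R,5E)-6,10-dimethyl-1-oxoundeca-5,9-dien-2-yl]cyclohex-1-en-1-yl]methyl acetate F3, which is isolated. AgOTf with 2,6-lutidine (CH2Cl2, −40 °C) then removes bromide while the ring bond anti to C–Br migrates (Tiffeneau-type contraction), and Et3N conjugates the alkene to give 19.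

Further compounds

F1 | step 9 | (2S)-1-[(1E,5E)-6,10-dimethylundeca-1,5,9-trien-1-yl]-2-(methoxymethyl)pyrrolidine | COC[C@@H]1CCCN1/C=C/CC/C=C(\C)CCC=C(C)C
F2 | step 11 | [(4R)-4-[(2R,5E)-6,10-dimethyl-1-oxoundeca-5,9-dien-2-yl]cyclohexa-1,5-dien-1-yl]methyl acetate | CC(=O)OCC1=CC[C@@H]([C@H](C=O)CC/C=C(\C)CCC=C(C)C)C=C1
F3 | step 12 | [(4S,5R,6R)-6-bromo-5-hydroxy-4-[(2R,5E)-6,10-dimethyl-1-oxoundeca-5,9-dien-2-yl]cyclohex-1-en-1-yl]methyl acetate | CC(=O)OCC1=CC[C@@H]([C@H](C=O)CC/C=C(\C)CCC=C(C)C)[C@@H](O)[C@@H]1Br
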